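**Plan**

- Retrosynthesis, last cuts first: the three benzyl ethers, then the C3–O bond (made from a C3–B bond with retention). Ring A is then cut at C4a–C5 and C8–C8a. This is possible because ring A carries OH on C6 and C8 and H on C5 and C7, with C8a α and C4a β to the C1 ketone, which is the pattern a 1-methoxy-1,3-bis(silyloxy)butadiene leaves on an α-bromoenone.
- Ring B is cut at C2–C3 and C4–C4a into an (E)-β-boryl aryl enone and a 1-amino-3-silyloxybutadiene. The enone comes from the ring C ynone, the ynone from an aryl aldehyde, and the aryl–CH2–pyranone bond from a Suzuki–Miyaura coupling.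
- Forward order: ring C aldehyde, alkynol, coupling with the pyranone, ynone, (Z)-iodoenone, boryl enone; ring B by the first cycloaddition with bromination in the same flask; ring A by the second cycloaddition with aromatisation; C–B oxidation; hydrogenolysis.
- Relative configuration: the 3,4-cis relation of oxygen and aroyl is the cis boron/aroyl geometry of the enone, carried through a suprafacial cycloaddition and a retentive C–B oxidation. Absolute configuration: (2R,5R)-2,5-diphenylpyrrolidine on the first diene.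
- Boron stays on C3 until ring A is complete, so that no β-leaving group sits next to the acidic C4–H while heat or base is applied.

Key step: step 14

Abbreviations: Ar = 2,4-bis(benzyloxy)-6-[(4-benzyloxy-2-oxo-2H-pyran-6-yl)methyl]phenyl; ArCO = the corresponding benzoyl group; Bpin = 4,4,5,5-tetramethyl-1,3,2-dioxaborolan-2-yl. Tetralone numbering (C1–C8a) is used for the bicycle; ring B cyclohexenones are numbered from their own carbonyl.

Assumption: the facial sense of the diphenylpyrrolidine diene follows the steric model given in step 11; if the antipodal bromoenone formed, the (2S,5S) amine would be used with no other change.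

Remark: the carbinol carbon made in step 2 is racemic and is removed by the oxidation in step 6.

**Route**

Step 1
Reactants: 1 1,3-bis(benzyloxy)-5-bromobenzene
Product: 2 2,4-bis(benzyloxy)-6-bromobenzaldehyde
Conditions: POCl3, DMF, 0 to 80 °C; then aq. NaOAc
Reagents that add atoms: N,N-dimethylformamide, CN(C)C=O; water, O
Why: Vilsmeier–Haack formylation, in which the chloroiminium ion should enter para to one benzyloxy group and ortho to the other, next to bromine, because the position between the two ethers is the more hindered one.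

Step 2
Reactants: 2 2,4-bis(benzyloxy)-6-bromobenzaldehyde
Product: 3 rac-1-[2,4-bis(benzyloxy)-6-bromophenyl]but-2-yn-1-ol
Conditions: MeC≡CMgBr, THF, −78 to 0 °C; aq. NH4Cl
Reagents that add atoms: 1-propynylmagnesium bromide, CC#C[Mg]Br
Why: Grignard addition of the alkynyl reagent to the aldehyde, which leaves the aryl bromide untouched and gives a racemic carbinol that is oxidised later.

Step 3
Reactants: 4 4-hydroxy-6-methyl-2H-pyran-2-one
Product: 5 4-(benzyloxy)-6-methyl-2H-pyran-2-one
Conditions: BnOH, PPh3, DIAD, THF, 0 °C to rt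
Reagents that add atoms: benzyl alcohol, OCc1ccccc1
Why: Mitsunobu O-alkylation of the acidic vinylogous acid, chosen because it should give the 4-O-benzyl ether without the C3-benzylation that accompanies base-mediated alkylation.

Step 4
Reactants: 5 4-(benzyloxy)-6-methyl-2H-pyran-2-one
Product: 6 4-(benzyloxy)-6-(chloromethyl)-2H-pyran-2-one
Conditions: LiN(SiMe3)2, THF, −78 °C; cannulated into C2Cl6, THF, −78 °C
Reagents that add atoms: hexachloroethane, ClC(Cl)(Cl)C(Cl)(Cl)Cl
Why: vinylogous deprotonation of the 6-methyl group followed by electrophilic chlorination of the lithium dienolate, the same enolate halogenation that converts 2,2,6-trimethyl-1,3-dioxin-4-one into its 6-chloromethyl derivative.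

Step 5
Reactants: 3 rac-1-[2,4-bis(benzyloxy)-6-bromophenyl]but-2-yn-1-ol; 6 4-(benzyloxy)-6-(chloromethyl)-2H-pyran-2-one
Product: 8 rac-4-(benzyloxy)-6-{[3,5-bis(benzyloxy)-2-(1-hydroxybut-2-yn-1-yl)phenyl]methyl}-2H-pyran-2-one, via arylboronate 7 (not isolated)
Conditions: B2pin2, PdCl2(dppf), KOAc, 1,4-dioxane, 90 °C; then 6, aq. K3PO4, 70 °C
Reagents that add atoms: none
Why: Miyaura borylation of the aryl bromide followed in the same flask by an sp2–sp3 Suzuki–Miyaura coupling with the allyl-type chloride, which makes the aryl–CH2 bond at the ring position meta to both ethers that electrophilic substitution cannot reach.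

Step 6
Reactants: 8 rac-4-(benzyloxy)-6-{[3,5-bis(benzyloxy)-2-(1-hydroxybut-2-yn-1-yl)phenyl]methyl}-2H-pyran-2-one
Product: 9 1-Ar-but-2-yn-1-one (ArCO–C≡C–CH3)
Conditions: MnO2, CH2Cl2, rt
Reagents that add atoms: none
Why: oxidation of a benzylic and propargylic alcohol with manganese dioxide, a neutral heterogeneous oxidation that should leave the benzyl ethers, the pyranone and the activated methylene alone.

Step 7
Reactants: 9 1-Ar-but-2-yn-1-one
Product: 10 (2Z)-1-Ar-3-iodobut-2-en-1-one
Conditions: NaI, AcOH, rt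
Reagents that add atoms: sodium iodide, [Na+].[I-]
Why: conjugate anti-hydroiodination of the ynone, in which iodide adds to the β-carbon and the allenol is protonated trans to it, so that iodine should end up cis to the carbonyl; a phosphine-catalysed addition of pinacolborane is avoided because Lewis bases with pinacolborane reduce ynone carbonyls.

Step 8
Reactants: 10 (2Z)-1-Ar-3-iodobut-2-en-1-one
Product: 11 (2E)-1-Ar-3-Bpin-but-2-en-1-one (boron cis to the carbonyl)
Conditions: B2pin2, PdCl2(dppf), KOAc, 1,4-dioxane, 70 °C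
Reagents that add atoms: bis(pinacolato)diboron, CC1(C)OB(OC1(C)C)B1OC(C)(C)C(C)(C)O1
Why: Miyaura borylation of an alkenyl iodide, which proceeds with retention of the double-bond geometry and so should keep boron cis to the aroyl group.

Step 9
Reactants: 12 (2R,5R)-2,5-diphenylpyrrolidine; 13 (3E)-4-methoxybut-3-en-2-one
Product: 14 (3E)-4-[(2R,5R)-2,5-diphenylpyrrolidin-1-yl]but-3-en-2-one
Conditions: MeOH, rt
Reagents that add atoms: none
Why: conjugate addition–elimination of the secondary amine on the vinylogous ester, the standard amine exchange that gives a vinylogous amide.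

Step 10
Reactants: 14 (3E)-4-[(2R,5R)-2,5-diphenylpyrrolidin-1-yl]but-3-en-2-one
Product: 15 (2R,5R)-1-[(1E)-3-(tert-butyldimethylsilyloxy)buta-1,3-dien-1-yl]-2,5-diphenylpyrrolidine
Conditions: KN(SiMe3)2, THF, −78 °C; TBSCl
Reagents that add atoms: tert-butyl(chloro)dimethylsilane, CC(C)(C)[Si](C)(C)Cl
Why: kinetic deprotonation of the methyl ketone and O-silylation of the enolate, the usual preparation of 1-amino-3-silyloxybutadienes.

Step 11
Reactants: 11 (2E)-1-Ar-3-Bpin-but-2-en-1-one; 15 (2R,5R)-1-[(1E)-3-(tert-butyldimethylsilyloxy)buta-1,3-dien-1-yl]-2,5-diphenylpyrrolidine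
Product: 18 (4S,5S)-4-ArCO-2-bromo-5-methyl-5-Bpin-cyclohex-2-en-1-one, via cycloadduct 16 (not isolated), via bromo amino ketone 17 (not isolated)
Conditions: toluene, 60–80 °C; then NBS, THF, −78 °C; then 1 M HCl, THF, 0 °C
Reagents that add atoms: N-bromosuccinimide, O=C1CCC(=O)N1Br
Why: Diels–Alder cycloaddition of the 1-amino-3-silyloxydiene with the boron-bearing enone (diene CH2 to the boron-bearing β-carbon, amino carbon to the α-carbon) is suprafacial, so the cis boron/aroyl geometry of 11 becomes the C4/C5 relative configuration, while the C2-symmetric diphenylpyrrolidine should let the aroyl group approach only through the diene quadrant not covered by a phenyl group, which fixes the absolute sense whether the aroyl group is endo or exo; N-bromosuccinimide then brominates the silyl enol ether at C2 at −78 °C, far faster than the benzyloxy arene or the pyranone, and acid expels the protonated auxiliary by β-elimination through the C2–H that is activated by carbonyl and bromine.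

Step 12
Reactants: 19 methyl acetoacetate
Product: 20 methyl 3-(trimethylsilyloxy)but-2-enoate
Conditions: TMSCl, Et3N, hexane, rt
Reagents that add atoms: chlorotrimethylsilane, C[Si](C)(C)Cl
Why: O-silylation of the β-keto ester enol, the standard first stage toward the bis(silyloxy)diene.

Step 13
Reactants: 20 methyl 3-(trimethylsilyloxy)but-2-enoate
Product: 21 1-methoxy-1,3-bis(trimethylsilyloxy)buta-1,3-diene (E/Z mixture)
Conditions: LiN(iPr)2, THF, −78 °C; TMSCl
Reagents that add atoms: chlorotrimethylsilane, C[Si](C)(C)Cl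
Why: γ-deprotonation of the silyloxy enoate and O-silylation of the resulting ester dienolate, the established preparation of this ketene acetal diene.

Step 14
Reactants: 18 (4S,5S)-4-ArCO-2-bromo-5-methyl-5-Bpin-cyclohex-2-en-1-one; 21 1-methoxy-1,3-bis(trimethylsilyloxy)buta-1,3-diene
Product: 23 (3S,4R)-4-ArCO-6,8-dihydroxy-3-methyl-3-Bpin-3,4-dihydronaphthalen-1(2H)-one, via bromo cycloadduct 22 (not isolated)
Conditions: 21 (3 equiv), toluene, 80 °C; then MeOH, NaHCO3, 0 °C to rt
Reagents that add atoms: none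
Why: The electron-rich ketene acetal diene 21 and the α-bromoenone 18, whose acceptor orbital is lowered by bromine, should combine in a thermal normal-demand Diels–Alder reaction in which the CH2 terminus of 21 bonds to the β-carbon C4a and the acetal carbon to the bromine-bearing C8a, giving the cis-fused adduct 22. Ring A thus closes as a six-membered carbocycle in a [4+2] cycloaddition (a stepwise Mukaiyama–Michael addition followed by closure onto the ester carbon would form the same two bonds), and the closest known reaction type is the cycloaddition–aromatisation of 1-alkoxy-1,3-bis(silyloxy)dienes with α-halo enones and haloquinones. In hydrogencarbonate-buffered methanol 22 should lose methoxytrimethylsilane from C8, tautomerise through C5–H to the 6,8-dioxygenated cyclohexadiene and then lose HBr across C4a–C8a, a step driven by aromatisation, while desilylation frees the two phenols. The centres formed at C4a, C8a and C8 are transient and vanish in the arene, so no new stereocentre is kept; C3 and C4 are carried through unchanged because C3 bears boron, which cannot leave as a β-nucleofuge, and because no base stronger than hydrogencarbonate meets the acidic C4–H. The step needs regioselectivity (oxygen on C6 and C8, not C5 and C7), which the match of the nucleophilic diene terminus with the enone β-carbon secures, and chemoselectivity for the bromoenone over the pyranone and the twisted aryl ketone, which the bromine activation and the absence of any Lewis acid secure.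

Step 15
Reactants: 23 (3S,4R)-4-ArCO-6,8-dihydroxy-3-methyl-3-Bpin-3,4-dihydronaphthalen-1(2H)-one
Product: 24 (3R,4S)-4-ArCO-3,6,8-trihydroxy-3-methyl-3,4-dihydronaphthalen-1(2H)-one
Conditions: NaBO3·4H2O, THF/H2O, 0 °C to rt
Reagents that add atoms: sodium perborate (drawn as the monomer), [Na+].[O-]OB=O
Why: oxidation of the tertiary boronate by peroxoborate with 1,2-migration of carbon from boron to oxygen, which occurs with retention and so should place the C3 hydroxyl cis to the aroyl group under mildly basic conditions that the new aldol should tolerate.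

Step 16
Reactants: 24 (3R,4S)-4-ArCO-3,6,8-trihydroxy-3-methyl-3,4-dihydronaphthalen-1(2H)-one
Product: 25 CNP0197349.1, (3R,4S)-4-{2,4-dihydroxy-6-[(4-hydroxy-2-oxo-2H-pyran-6-yl)methyl]benzoyl}-3,6,8-trihydroxy-3-methyl-3,4-dihydronaphthalen-1(2H)-one
Conditions: H2 (1 atm), 10% Pd/C, EtOAc, rt
Reagents that add atoms: none
Why: hydrogenolysis of the two aryl benzyl ethers and the pyranone benzyl ether under neutral conditions, stopped at full debenzylation so that the pyranone double bonds and the aldol are not touched.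

**Compound list**

1 | 1,3-bis(benzyloxy)-5-bromobenzene | Brc1cc(OCc2ccccc2)cc(OCc2ccccc2)c1 | starting material
2 | 2,4-bis(benzyloxy)-6-bromobenzaldehyde | O=Cc1c(OCc2ccccc2)cc(OCc2ccccc2)cc1Br | intermediate
3 | rac-1-[2,4-bis(benzyloxy)-6-bromophenyl]but-2-yn-1-ol | CC#CC(O)c1c(OCc2ccccc2)cc(OCc2ccccc2)cc1Br | intermediate
4 | 4-hydroxy-6-methyl-2H-pyran-2-one | Cc1cc(O)cc(=O)o1 | starting material
5 | 4-(benzyloxy)-6-methyl-2H-pyran-2-one | Cc1cc(OCc2ccccc2)cc(=O)o1 | intermediate
6 | 4-(benzyloxy)-6-(chloromethyl)-2H-pyran-2-one | ClCc1cc(OCc2ccccc2)cc(=O)o1 | intermediate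
7 | rac-1-[2,4-bis(benzyloxy)-6-Bpin-phenyl]but-2-yn-1-ol (not isolated) | CC#CC(O)c1c(OCc2ccccc2)cc(OCc2ccccc2)cc1B1OC(C)(C)C(C)(C)O1 | intermediate
8 | rac-4-(benzyloxy)-6-{[3,5-bis(benzyloxy)-2-(1-hydroxybut-2-yn-1-yl)phenyl]methyl}-2H-pyran-2-one | CC#CC(O)c1c(OCc2ccccc2)cc(OCc2ccccc2)cc1Cc1cc(OCc2ccccc2)cc(=O)o1 | intermediate
9 | 1-Ar-but-2-yn-1-one | CC#CC(=O)c1c(OCc2ccccc2)cc(OCc2ccccc2)cc1Cc1cc(OCc2ccccc2)cc(=O)o1 | intermediate
10 | (2Z)-1-Ar-3-iodobut-2-en-1-one (iodine cis to the carbonyl) | C/C(I)=C/C(=O)c1c(OCc2ccccc2)cc(OCc2ccccc2)cc1Cc1cc(OCc2ccccc2)cc(=O)o1 | intermediate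
11 | (2E)-1-Ar-3-Bpin-but-2-en-1-one (boron cis to the carbonyl) | C/C(B1OC(C)(C)C(C)(C)O1)=C/C(=O)c1c(OCc2ccccc2)cc(OCc2ccccc2)cc1Cc1cc(OCc2ccccc2)cc(=O)o1 | intermediate
12 | (2R,5R)-2,5-diphenylpyrrolidine | N1[C@@H](c2ccccc2)CC[C@@H]1c1ccccc1 | starting material
13 | (3E)-4-methoxybut-3-en-2-one | CO/C=C/C(C)=O | starting material
14 | (3E)-4-[(2R,5R)-2,5-diphenylpyrrolidin-1-yl]but-3-en-2-one | CC(=O)/C=C/N1[C@@H](c2ccccc2)CC[C@@H]1c1ccccc1 | intermediate
15 | (2R,5R)-1-[(1E)-3-(tert-butyldimethylsilyloxy)buta-1,3-dien-1-yl]-2,5-diphenylpyrrolidine | C=C(O[Si](C)(C)C(C)(C)C)/C=C/N1[C@@H](c2ccccc2)CC[C@@H]1c1ccccc1 | intermediate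
16 | 4-ArCO-1-(tert-butyldimethylsilyloxy)-5-methyl-3-[(2R,5R)-2,5-diphenylpyrrolidin-1-yl]-5-Bpin-cyclohex-1-ene; C4 and C5 as in 18, C3 as formed (not isolated) | C[C@@]1(B2OC(C)(C)C(C)(C)O2)CC(O[Si](C)(C)C(C)(C)C)=CC(N2[C@@H](c3ccccc3)CC[C@@H]2c2ccccc2)[C@@H]1C(=O)c1c(OCc2ccccc2)cc(OCc2ccccc2)cc1Cc1cc(OCc2ccccc2)cc(=O)o1 | intermediate
17 | 4-ArCO-2-bromo-5-methyl-3-[(2R,5R)-2,5-diphenylpyrrolidin-1-yl]-5-Bpin-cyclohexan-1-one; C4 and C5 as in 18, C2 and C3 as formed (not isolated) | C[C@@]1(B2OC(C)(C)C(C)(C)O2)CC(=O)C(Br)C(N2[C@@H](c3ccccc3)CC[C@@H]2c2ccccc2)[C@@H]1C(=O)c1c(OCc2ccccc2)cc(OCc2ccccc2)cc1Cc1cc(OCc2ccccc2)cc(=O)o1 | intermediate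
18 | (4S,5S)-4-ArCO-2-bromo-5-methyl-5-Bpin-cyclohex-2-en-1-one | C[C@@]1(B2OC(C)(C)C(C)(C)O2)CC(=O)C(Br)=C[C@@H]1C(=O)c1c(OCc2ccccc2)cc(OCc2ccccc2)cc1Cc1cc(OCc2ccccc2)cc(=O)o1 | intermediate
19 | methyl acetoacetate | COC(=O)CC(C)=O | starting material
20 | methyl 3-(trimethylsilyloxy)but-2-enoate | COC(=O)C=C(C)O[Si](C)(C)C | intermediate
21 | 1-methoxy-1,3-bis(trimethylsilyloxy)buta-1,3-diene (E/Z mixture) | COC(O[Si](C)(C)C)=CC(=C)O[Si](C)(C)C | intermediate
22 | cis-fused 8a-bromo-8-methoxy-6,8-bis(trimethylsilyloxy) cycloadduct of 18 and 21; C3 and C4 as in 18, C4a, C8 and C8a as formed (not isolated) | C[C@@]1(B2OC(C)(C)C(C)(C)O2)CC(=O)C2(Br)C(CC(O[Si](C)(C)C)=CC2(OC)O[Si](C)(C)C)[C@@H]1C(=O)c1c(OCc2ccccc2)cc(OCc2ccccc2)cc1Cc1cc(OCc2ccccc2)cc(=O)o1 | intermediate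
23 | (3S,4R)-4-ArCO-6,8-dihydroxy-3-methyl-3-Bpin-3,4-dihydronaphthalen-1(2H)-one | C[C@@]1(B2OC(C)(C)C(C)(C)O2)CC(=O)c2c(O)cc(O)cc2[C@@H]1C(=O)c1c(OCc2ccccc2)cc(OCc2ccccc2)cc1Cc1cc(OCc2ccccc2)cc(=O)o1 | intermediate
24 | (3R,4S)-4-ArCO-3,6,8-trihydroxy-3-methyl-3,4-dihydronaphthalen-1(2H)-one | C[C@@]1(O)CC(=O)c2c(O)cc(O)cc2[C@@H]1C(=O)c1c(OCc2ccccc2)cc(OCc2ccccc2)cc1Cc1cc(OCc2ccccc2)cc(=O)o1 | intermediate
25 | CNP0197349.1, (3R,4S)-4-{2,4-dihydroxy-6-[(4-hydroxy-2-oxo-2H-pyran-6-yl)methyl]benzoyl}-3,6,8-trihydroxy-3-methyl-3,4-dihydronaphthalen-1(2H)-one | C[C@@]1(O)CC(=O)c2c(O)cc(O)cc2[C@@H]1C(=O)c1c(O)cc(O)cc1Cc1cc(O)cc(=O)o1 | target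

**Step count and risks**

Total step count: 16 steps.
Longest linear sequence: 10 steps (steps 1, 2, 5, 6, 7, 8, 11, 14, 15, 16).

Steps most likely to fail:

1. Step 11. The cycloaddition has to form a bond at a fully substituted, boron-bearing β-carbon next to a very bulky auxiliary, so it may be slow, and facial discrimination may erode at the temperature needed. The fallback sets out from 11. Cycloaddition with the commercial, less hindered 1-(dimethylamino)-3-(tert-butyldimethylsilyloxy)buta-1,3-diene, followed by the same N-bromosuccinimide and acid treatment, should give racemic bromoenone through the racemic dimethylamino cycloadduct F1 and the racemic bromo dimethylamino ketone F2. The enantiomers are then separated by preparative chromatography on a chiral stationary phase, the antipodal bromoenone F3 is set aside, and the route is rejoined at 18.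

2. Step 14. In the cis-fused adduct the C4a hydrogen and the bromine are syn, so loss of HBr may stall. In addition, the bromine of the α-bromo dicarbonyl stage may be transferred to excess diene, which would leave a reduced adduct that cannot aromatise. The fallback sets out from 11 and 15. The cycloadduct 16 is quenched with PhSCl in place of N-bromosuccinimide to give the phenylthio amino ketone F4, acid then gives the 2-(phenylthio)enone F5, and mCPBA at −78 °C gives the sulfoxide F6. Heating F6 with 21 in toluene should give the sulfinyl cycloadduct F7, in which the sulfoxide is syn to the C4a hydrogen and leaves thermally as benzenesulfenic acid without any base. Buffered methanol then returns the route to 23.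

3. Step 15. Oxidation of the hindered tertiary boronate may be slow, and on long exposure to basic peroxide the electron-rich hydroxyaryl ketone may be cleaved or the new aldol may dehydrate toward a naphthol. The fallback sets out from 18. Buffered perborate oxidation at this earlier, phenol-free stage should give the hydroxy bromoenone F8, which is silylated under neutral conditions with 1-(trimethylsilyl)imidazole to the trimethylsilyl ether F9. Annulation with 21 as in step 14 passes through the bromo cycloadduct F10 to the tertiary silyl ether F11, and brief PPTS in methanol removes the silyl group, so the route is rejoined at 24.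

Further compounds
F1 | step 11 | racemic 4-ArCO-1-(tert-butyldimethylsilyloxy)-3-(dimethylamino)-5-methyl-5-Bpin-cyclohex-1-ene, ArCO and Bpin cis, one enantiomer drawn (not isolated) | C[C@@]1(B2OC(C)(C)C(C)(C)O2)CC(O[Si](C)(C)C(C)(C)C)=CC(N(C)C)[C@@H]1C(=O)c1c(OCc2ccccc2)cc(OCc2ccccc2)cc1Cc1cc(OCc2ccccc2)cc(=O)o1
F2 | step 11 | racemic 4-ArCO-2-bromo-3-(dimethylamino)-5-methyl-5-Bpin-cyclohexan-1-one, ArCO and Bpin cis, one enantiomer drawn (not isolated) | C[C@@]1(B2OC(C)(C)C(C)(C)O2)CC(=O)C(Br)C(N(C)C)[C@@H]1C(=O)c1c(OCc2ccccc2)cc(OCc2ccccc2)cc1Cc1cc(OCc2ccccc2)cc(=O)o1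
F3 | step 11 | (4R,5R)-4-ArCO-2-bromo-5-methyl-5-Bpin-cyclohex-2-en-1-one, the enantiomer of 18 | C[C@]1(B2OC(C)(C)C(C)(C)O2)CC(=O)C(Br)=C[C@H]1C(=O)c1c(OCc2ccccc2)cc(OCc2ccccc2)cc1Cc1cc(OCc2ccccc2)cc(=O)o1
F4 | step 14 | 4-ArCO-5-methyl-3-[(2R,5R)-2,5-diphenylpyrrolidin-1-yl]-2-(phenylthio)-5-Bpin-cyclohexan-1-one, C4 and C5 as in 18 (not isolated) | C[C@@]1(B2OC(C)(C)C(C)(C)O2)CC(=O)C(Sc2ccccc2)C(N2[C@@H](c3ccccc3)CC[C@@H]2c2ccccc2)[C@@H]1C(=O)c1c(OCc2ccccc2)cc(OCc2ccccc2)cc1Cc1cc(OCc2ccccc2)cc(=O)o1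
F5 | step 14 | 4-ArCO-5-methyl-2-(phenylthio)-5-Bpin-cyclohex-2-en-1-one, C4 and C5 as in 18 | C[C@@]1(B2OC(C)(C)C(C)(C)O2)CC(=O)C(Sc2ccccc2)=C[C@@H]1C(=O)c1c(OCc2ccccc2)cc(OCc2ccccc2)cc1Cc1cc(OCc2ccccc2)cc(=O)o1
F6 | step 14 | 4-ArCO-5-methyl-2-(phenylsulfinyl)-5-Bpin-cyclohex-2-en-1-one, C4 and C5 as in 18, mixture at sulfur | C[C@@]1(B2OC(C)(C)C(C)(C)O2)CC(=O)C(S(=O)c2ccccc2)=C[C@@H]1C(=O)c1c(OCc2ccccc2)cc(OCc2ccccc2)cc1Cc1cc(OCc2ccccc2)cc(=O)o1
F7 | step 14 | cis-fused 8-methoxy-8a-(phenylsulfinyl)-6,8-bis(trimethylsilyloxy) cycloadduct of F6 and 21 (not isolated) | C[C@@]1(B2OC(C)(C)C(C)(C)O2)CC(=O)C2(S(=O)c3ccccc3)C(CC(O[Si](C)(C)C)=CC2(OC)O[Si](C)(C)C)[C@@H]1C(=O)c1c(OCc2ccccc2)cc(OCc2ccccc2)cc1Cc1cc(OCc2ccccc2)cc(=O)o1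
F8 | step 15 | (4S,5R)-4-ArCO-2-bromo-5-hydroxy-5-methylcyclohex-2-en-1-one | C[C@@]1(O)CC(=O)C(Br)=C[C@@H]1C(=O)c1c(OCc2ccccc2)cc(OCc2ccccc2)cc1Cc1cc(OCc2ccccc2)cc(=O)o1
F9 | step 15 | (4S,5R)-4-ArCO-2-bromo-5-methyl-5-(trimethylsilyloxy)cyclohex-2-en-1-one | C[C@@]1(O[Si](C)(C)C)CC(=O)C(Br)=C[C@@H]1C(=O)c1c(OCc2ccccc2)cc(OCc2ccccc2)cc1Cc1cc(OCc2ccccc2)cc(=O)o1
F10 | step 15 | cis-fused 8a-bromo-8-methoxy-3,6,8-tris(trimethylsilyloxy) cycloadduct of F9 and 21 (not isolated) | C[C@@]1(O[Si](C)(C)C)CC(=O)C2(Br)C(CC(O[Si](C)(C)C)=CC2(OC)O[Si](C)(C)C)[C@@H]1C(=O)c1c(OCc2ccccc2)cc(OCc2ccccc2)cc1Cc1cc(OCc2ccccc2)cc(=O)o1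
F11 | step 15 | (3R,4S)-4-ArCO-6,8-dihydroxy-3-methyl-3-(trimethylsilyloxy)-3,4-dihydronaphthalen-1(2H)-one | C[C@@]1(O[Si](C)(C)C)CC(=O)c2c(O)cc(O)cc2[C@@H]1C(=O)c1c(OCc2ccccc2)cc(OCc2ccccc2)cc1Cc1cc(OCc2ccccc2)cc(=O)o1
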